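Ring B, the cyclohexane between the seven-membered lactone (ring A) and the cage, is reached by contraction of a cycloheptane. (+)-Verbenone is edited to a 2,3-epoxy-3-methylcycloheptanone. A Lewis acid then shifts the ketone carbon C9 from C1 to C10. This single operation makes the C9–C10 bond, sets quaternary C10 (methyl, C1, C5, C9) by inversion at the epoxide, and expels C1 from the ring as the formyl carbon that ends as the β-olefinic carbon of ring A. The exploited feature is this 2-acyl-2-formyl pattern around C10. The C9 ketone then directs both alkylations at C8 and the cyclopentenone annulation that open the cage.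

Key step: step 5

Atom labels:
- Ring A = O–C4(CH3)2–C5–C10–C1=C2–C3(=O).
- Ring B = C5–C6–C7–C8–C9–C10.
- Cage: C11 (CH joined to C9, C12, C17), C12 (bears =CH2), C13 (quaternary, bears CH2O), C14 (lactone α-CH), C15 (CH2), C16 (C–CH3), C17 (ketone), C18 (CH2 between C8 and C16).
- Ring C = C8, C9, C11, C12, C13. Ring D = C8, C9, C11, C17, C16, C18. Ring E = C8, C18, C16, C15, C14, C13.

Remark: centres that are erased or equilibrated later (C8 in 11, C13 in 15, C14 and C16 up to step 17, C17 in 24 and 25) are carried as mixtures and are left undefined in the SMILES.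

Step 1
Reactants: 1 (1R,5R)-(+)-verbenone
Product: 2 (R)-4-(2-hydroxypropan-2-yl)-3-methylcyclohex-2-en-1-one
Conditions: H2SO4 (cat.), THF–H2O, 50 °C
Reagents that add atoms: water, O
Why: Acid-promoted cyclobutane fragmentation of a pinane ketone (retro-Prins type) should break the bond between the α-bridgehead and CMe2, water traps the tertiary cation, and the dienol returns to the enone while the C5 stereocentre is untouched.

Step 2
Reactants: 2 (R)-4-(2-hydroxypropan-2-yl)-3-methylcyclohex-2-en-1-one
Product: 3 (R)-4-[2-(tert-butyldimethylsilyloxy)propan-2-yl]-3-methylcyclohex-2-en-1-one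
Conditions: TBSOTf, 2,6-lutidine, CH2Cl2, 0 °C
Reagents that add atoms: tert-butyldimethylsilyl triflate, CC(C)(C)[Si](C)(C)OS(=O)(=O)C(F)(F)F
Why: Silyl triflate silylation is the standard way to protect a hindered tertiary alcohol.

Step 3
Reactants: 3 (R)-4-[2-(tert-butyldimethylsilyloxy)propan-2-yl]-3-methylcyclohex-2-en-1-one
Product: 5 (R)-4-[2-(tert-butyldimethylsilyloxy)propan-2-yl]-3-methylcyclohept-2-en-1-one, via α-silyl ketone 4 (not isolated)
Conditions: TMSCHN2, BF3·OEt2, CH2Cl2, −78 to −20 °C; then 1 M HCl, THF, 0 °C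
Reagents that add atoms: (trimethylsilyl)diazomethane, C[Si](C)(C)C=[N+]=[N-]
Why: In the Tiffeneau–Demjanov-type (Büchner–Curtius–Schlotterbeck) homologation of an enone the saturated α′-carbon should migrate rather than the vinyl carbon, which inserts C8 between C9 and C7.

Step 4
Reactants: 5 (R)-4-[2-(tert-butyldimethylsilyloxy)propan-2-yl]-3-methylcyclohept-2-en-1-one
Product: 6 2,3-epoxy-3-methyl-4-[2-(tert-butyldimethylsilyloxy)propan-2-yl]cycloheptan-1-one, epoxide oxygen anti to the C5 side chain
Conditions: H2O2 (30 %), NaOH, MeOH, 0 °C to rt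
Reagents that add atoms: hydrogen peroxide, OO
Why: In the Weitz–Scheffer epoxidation hydroperoxide should add to C10 from the face opposite the bulky silyloxyisopropyl group on neighbouring C5, which sets both epoxide carbons.

Step 5
Reactants: 6 2,3-epoxy-3-methyl-4-[2-(tert-butyldimethylsilyloxy)propan-2-yl]cycloheptan-1-one
Product: 7 2-formyl-2-methyl-3-[2-(tert-butyldimethylsilyloxy)propan-2-yl]cyclohexan-1-one, formyl trans and methyl cis to the C5 side chain
Conditions: BF3·OEt2, CH2Cl2, −20 °C, short contact; cold NaHCO3 quench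
Reagents that add atoms: none
Why: BF3 binds the epoxide oxygen and the C10–O bond, which leads to a tertiary cation remote from the carbonyl, lengthens while the acyl carbon C9 shifts from C1 to C10 on the face opposite the leaving oxygen and C1 collapses to the aldehyde. This is the House–Meinwald rearrangement of α,β-epoxy ketones, the type by which β-methyl epoxycycloalkanones contract to 2-formyl-2-methylcycloalkanones. No cyclisation is involved: the six-membered ring arises by a suprafacial 1,2-shift that replaces the C1 bridge between C9 and C10 by a direct bond. C10 is the only new stereocentre and is fixed by inversion at the epoxide carbon, so its configuration comes from the epoxide face that C5 dictated in step 4. The step needs acyl shift to beat hydride shift from C1 or C5 and to beat loss of the silyl ether, and the high migratory aptitude of acyl groups, the alignment of the ring C1–C9 bond and the short cold contact should secure this. The non-enolisable keto aldehyde is carried on at once because nucleophiles can remove its formyl group.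

Step 6
Reactants: 7 2-formyl-2-methyl-3-[2-(tert-butyldimethylsilyloxy)propan-2-yl]cyclohexan-1-one
Product: 8 2-methyl-2-vinyl-3-[2-(tert-butyldimethylsilyloxy)propan-2-yl]cyclohexan-1-one
Conditions: Ph3PCH3Br, KHMDS, THF, −78 to 0 °C (1.05 equiv of ylide)
Reagents that add atoms: methylenetriphenylphosphorane, C=P(c1ccccc1)(c1ccccc1)c1ccccc1
Why: In the Wittig methylenation the aldehyde should react far faster than the ketone next to a quaternary carbon, and no stereocentre is touched.

Step 7
Reactants: 9 methacrolein
Product: 10 2-(1-bromopropan-2-yl)-1,3-dioxolane (racemic)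
Conditions: HBr (gas), ethylene glycol, CH2Cl2, 0 °C
Reagents that add atoms: hydrogen bromide, Br; ethylene glycol, OCCO
Why: Conjugate hydrobromination of the enal with acetalisation in the same pot is the usual way to β-bromo acetals.

Step 8
Reactants: 8 2-methyl-2-vinyl-3-[2-(tert-butyldimethylsilyloxy)propan-2-yl]cyclohexan-1-one; 10 2-(1-bromopropan-2-yl)-1,3-dioxolane
Product: 11 C8-monoalkylated ketone bearing the CH2CH(CH3)(1,3-dioxolan-2-yl) chain (C18, C16, C17)
Conditions: LDA, THF, −78 °C; 10, NaI (cat.), DMPU, −78 °C to rt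
Reagents that add atoms: none
Why: This is an enolate alkylation in which only C8 can be deprotonated because C10 is quaternary, and the C8 and C16 epimers are erased in steps 9 and 17.

Step 9
Reactants: 11 C8-monoalkylated ketone
Product: 12 C8-quaternary ketone, allyl group (future C13, C12, C11) anti to the C10 methyl group
Conditions: KHMDS, THF, −78 °C; allyl bromide, −78 to 0 °C
Reagents that add atoms: allyl bromide, C=CCBr
Why: In this enolate allylation the tetrasubstituted C8=C9 enolate should be attacked from the face opposite the axial C10 methyl group, which places the allyl carbon on the C13 side and C18 syn to that methyl group.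

Step 10
Reactants: 12 C8-quaternary allyl ketone
Product: 13 1,4-diketone (2-oxopropyl group on C8)
Conditions: PdCl2 (10 mol %), CuCl, O2 (1 atm), DMF–H2O, rt
Reagents that add atoms: water, O
Why: The Tsuji–Wacker oxidation should select the unhindered allyl group because the vinyl group on quaternary C10 is shielded.

Step 11
Reactants: 13 1,4-diketone
Product: 14 bicyclic cyclopentenone (ring C: C12 ketone, C11=C9 double bond)
Conditions: KOH, xylenes, 110 °C, Dean–Stark trap
Reagents that add atoms: none
Why: In this intramolecular aldol condensation (5-exo-trig) the methyl carbon C11 attacks the non-enolisable C9 ketone, and loss of water drives the closure as it does for other 1,4-diketones whose ring ketone lies between two quaternary carbons.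

Step 12
Reactants: 14 bicyclic cyclopentenone
Product: 15 C13-(methoxycarbonylmethyl) cyclopentenone
Conditions: LDA, THF, −78 °C; methyl bromoacetate, DMPU, −78 to −30 °C
Reagents that add atoms: methyl bromoacetate, COC(=O)CBr
Why: This is alkylation of the cross-conjugated enolate, since C13 carries the only acidic hydrogens of the enone, and it brings in C14 and the lactone carbonyl.

Step 13
Reactants: 15 C13-(methoxycarbonylmethyl) cyclopentenone
Product: 17 spiro-γ-lactone cyclopentenone (CH2O anti and C14 syn to the C18 chain), via hydroxymethyl ester 16 (not isolated)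
Conditions: KOtBu (0.3 equiv), monomeric CH2O, THF, −40 to 0 °C
Reagents that add atoms: formaldehyde, C=O
Why: This is aldol addition of the thermodynamic C13 enolate followed by lactonisation (5-exo-trig), and formaldehyde should approach anti to the branched C18 chain on neighbouring C8, which sets quaternary C13 before ring closure makes the addition irreversible.

Step 14
Reactants: 17 spiro-γ-lactone cyclopentenone
Product: 18 C14-(dimethylaminomethyl) lactone (Mannich base, brings in C15)
Conditions: LDA, THF, −78 °C; dimethylmethyleneammonium iodide, −78 °C to rt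
Reagents that add atoms: Eschenmoser's salt, C=[N+](C)C.[I-]
Why: In this Mannich reaction the lactone α-carbon is the only position that can be deprotonated, because the enone has no acidic hydrogen left.

Step 15
Reactants: 18 Mannich base enone
Product: 19 cis-fused cyclopentanone (C9–H syn to C18 and to the C10 methyl group)
Conditions: Li (2.5 equiv), NH3(l), THF, t-BuOH (1 equiv), −78 °C; NH4Cl
Reagents that add atoms: none
Why: In the dissolving-metal (Birch-type) enone reduction the small proton should add to C9 so that rings B and C are cis-fused, because the cyclopentene-like enolate cannot hold a trans fusion, and the enone is reduced well before lactone, alkene or acetal.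

Step 16
Reactants: 19 cis-fused cyclopentanone
Product: 20 keto aldehyde (free C17 formyl group)
Conditions: 1 M HCl, THF, rt; NaHCO3
Reagents that add atoms: water, O
Why: Mild acetal hydrolysis should leave the tertiary silyl ether in place.

Step 17
Reactants: 20 keto aldehyde
Product: 24 cage hydroxy ketone (rings D and E closed, C12 ketone, C17 carbinol), via ammonium iodide 21 (not isolated), via methylene lactone 22 (not isolated), via Michael adduct 23 (not isolated)
Conditions: MeI, CH2Cl2, rt; then DBU, 0 °C to rt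
Reagents that add atoms: none
Why: Quaternisation and Hofmann-type E1cB elimination unmask the α-methylene lactone, the aldehyde enolate C16 adds to C15 (intramolecular Michael addition, 6-endo-trig), and C11 closes on the formyl carbon (intramolecular aldol addition, 6-exo-trig), both additions being reversible so that C16, C14 and C11 should settle in the only arrangement the cage allows.

Step 18
Reactants: 24 cage hydroxy ketone
Product: 25 C12-methylene cage alcohol
Conditions: Zn, CH2Br2, TiCl4, THF–CH2Cl2, 0 °C to rt
Reagents that add atoms: dibromomethane, BrCBr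
Why: The Lombardo methylenation is non-basic, so retro-aldol cleavage is avoided and the lactone is left alone, and it is well suited to hindered bicyclo[3.2.1]octanone carbonyl groups.

Step 19
Reactants: 25 C12-methylene cage alcohol
Product: 26 cage ketone silyl ether
Conditions: Dess–Martin periodinane, NaHCO3, CH2Cl2, rt
Reagents that add atoms: none
Why: Dess–Martin oxidation gives the C17 ketone, and the β,γ-double bond cannot move into conjugation because C11 is a bridgehead.

Step 20
Reactants: 26 cage ketone silyl ether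
Product: 27 cage ketone tertiary alcohol
Conditions: HF·pyridine, THF, 0 °C to rt
Reagents that add atoms: none
Why: Fluoride-mediated desilylation under weakly acidic conditions avoids retro-Michael opening of the cage.

Step 21
Reactants: 27 cage ketone tertiary alcohol
Product: 28 acrylate ester of the C4 alcohol
Conditions: acryloyl chloride, i-Pr2NEt, DMAP (cat.), CH2Cl2, 0 °C to rt
Reagents that add atoms: acryloyl chloride, C=CC(=O)Cl
Why: DMAP-catalysed acylation brings in C2 and C3 at the only hydroxyl group.

Step 22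
Reactants: 28 acrylate ester
Product: 29 CNP0136584.3 (target)
Conditions: second-generation Hoveyda–Grubbs catalyst (10 mol %), toluene, 90 °C, high dilution
Reagents that add atoms: none
Why: Ring-closing metathesis of the acrylate and the C10 vinyl group closes ring A with the Z C1=C2 bond that the seven-membered ring enforces, and the hindered 1,1-disubstituted C12 methylene should stay out of the reaction.

Compound list
1 | (1R,5R)-(+)-verbenone | CC1=CC(=O)[C@@H]2C[C@H]1C2(C)C | starting material
2 | (R)-4-(2-hydroxypropan-2-yl)-3-methylcyclohex-2-en-1-one | CC1=CC(=O)CC[C@H]1C(C)(C)O | intermediate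
3 | TBS ether of 2 | CC1=CC(=O)CC[C@H]1C(C)(C)O[Si](C)(C)C(C)(C)C | intermediate
4 | α-trimethylsilyl cycloheptenone | CC1=CC(=O)C([Si](C)(C)C)CC[C@H]1C(C)(C)O[Si](C)(C)C(C)(C)C | intermediate
5 | (R)-3-methyl-4-(silyloxyisopropyl)cyclohept-2-en-1-one | CC1=CC(=O)CCC[C@H]1C(C)(C)O[Si](C)(C)C(C)(C)C | intermediate
6 | epoxy ketone, oxygen anti to the C5 side chain | C[C@@]12O[C@@H]1C(=O)CCC[C@H]2C(C)(C)O[Si](C)(C)C(C)(C)C | intermediate
7 | 2-formyl-2-methyl cyclohexanone, formyl trans to the C5 side chain | O=C[C@]1(C)C(=O)CCC[C@H]1C(C)(C)O[Si](C)(C)C(C)(C)C | intermediate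
8 | 2-methyl-2-vinyl cyclohexanone | C=C[C@]1(C)C(=O)CCC[C@H]1C(C)(C)O[Si](C)(C)C(C)(C)C | intermediate
9 | methacrolein | C=C(C)C=O | starting material
10 | 2-(1-bromopropan-2-yl)-1,3-dioxolane | CC(CBr)C1OCCO1 | intermediate
11 | C8-monoalkylated ketone | C=C[C@]1(C)C(=O)C(CC(C)C2OCCO2)CC[C@H]1C(C)(C)O[Si](C)(C)C(C)(C)C | intermediate
12 | C8-quaternary allyl ketone | C=C[C@]1(C)C(=O)[C@@](CC=C)(CC(C)C2OCCO2)CC[C@H]1C(C)(C)O[Si](C)(C)C(C)(C)C | intermediate
13 | 1,4-diketone | C=C[C@]1(C)C(=O)[C@@](CC(C)=O)(CC(C)C2OCCO2)CC[C@H]1C(C)(C)O[Si](C)(C)C(C)(C)C | intermediate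
14 | bicyclic cyclopentenone | C=C[C@]1(C)C2=CC(=O)C[C@]2(CC(C)C3OCCO3)CC[C@H]1C(C)(C)O[Si](C)(C)C(C)(C)C | intermediate
15 | C13-(methoxycarbonylmethyl) cyclopentenone | C=C[C@]1(C)C2=CC(=O)C(CC(=O)OC)[C@]2(CC(C)C3OCCO3)CC[C@H]1C(C)(C)O[Si](C)(C)C(C)(C)C | intermediate
16 | C13-hydroxymethyl ester | C=C[C@]1(C)C2=CC(=O)[C@@](CO)(CC(=O)OC)[C@]2(CC(C)C3OCCO3)CC[C@H]1C(C)(C)O[Si](C)(C)C(C)(C)C | intermediate
17 | spiro-γ-lactone cyclopentenone | C=C[C@]1(C)C2=CC(=O)[C@]4(COC(=O)C4)[C@]2(CC(C)C3OCCO3)CC[C@H]1C(C)(C)O[Si](C)(C)C(C)(C)C | intermediate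
18 | Mannich base enone | C=C[C@]1(C)C2=CC(=O)[C@]4(COC(=O)C4CN(C)C)[C@]2(CC(C)C3OCCO3)CC[C@H]1C(C)(C)O[Si](C)(C)C(C)(C)C | intermediate
19 | cis-fused cyclopentanone | C=C[C@]1(C)[C@@H]2CC(=O)[C@]4(COC(=O)C4CN(C)C)[C@]2(CC(C)C3OCCO3)CC[C@H]1C(C)(C)O[Si](C)(C)C(C)(C)C | intermediate
20 | keto aldehyde | C=C[C@]1(C)[C@@H]2CC(=O)[C@]4(COC(=O)C4CN(C)C)[C@]2(CC(C)C=O)CC[C@H]1C(C)(C)O[Si](C)(C)C(C)(C)C | intermediate
21 | trimethylammonium iodide | C=C[C@]1(C)[C@@H]2CC(=O)[C@]4(COC(=O)C4C[N+](C)(C)C)[C@]2(CC(C)C=O)CC[C@H]1C(C)(C)O[Si](C)(C)C(C)(C)C.[I-] | intermediate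
22 | α-methylene lactone keto aldehyde | C=C[C@]1(C)[C@@H]2CC(=O)[C@]4(COC(=O)C4=C)[C@]2(CC(C)C=O)CC[C@H]1C(C)(C)O[Si](C)(C)C(C)(C)C | intermediate
23 | Michael adduct (ring E closed, C16 formyl) | O=C[C@]1(C)C[C@@H]2C(=O)OC[C@]23C(=O)C[C@@H]4[C@@]3(C1)CC[C@@H](C(C)(C)O[Si](C)(C)C(C)(C)C)[C@]4(C)C=C | intermediate
24 | cage hydroxy ketone | O=C1[C@@H]2C(O)[C@]3(C)C[C@@H]4C(=O)OC[C@]14[C@@]1(CC[C@@H](C(C)(C)O[Si](C)(C)C(C)(C)C)[C@](C)(C=C)[C@H]21)C3 | intermediate
25 | C12-methylene cage alcohol | C=C1[C@@H]2C(O)[C@]3(C)C[C@@H]4C(=O)OC[C@]14[C@@]1(CC[C@@H](C(C)(C)O[Si](C)(C)C(C)(C)C)[C@](C)(C=C)[C@H]21)C3 | intermediate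
26 | cage ketone silyl ether | C=C1[C@@H]2C(=O)[C@]3(C)C[C@@H]4C(=O)OC[C@]14[C@@]1(CC[C@@H](C(C)(C)O[Si](C)(C)C(C)(C)C)[C@](C)(C=C)[C@H]21)C3 | intermediate
27 | cage ketone tertiary alcohol | C=C1[C@@H]2C(=O)[C@]3(C)C[C@@H]4C(=O)OC[C@]14[C@@]1(CC[C@@H](C(C)(C)O)[C@](C)(C=C)[C@H]21)C3 | intermediate
28 | acrylate ester | C=C1[C@@H]2C(=O)[C@]3(C)C[C@@H]4C(=O)OC[C@]14[C@@]1(CC[C@@H](C(C)(C)OC(=O)C=C)[C@](C)(C=C)[C@H]21)C3 | intermediate
29 | CNP0136584.3 | C=C1[C@@H]2C(=O)[C@]3(C)C[C@@H]4C(=O)OC[C@]14[C@@]1(CC[C@H]4C(C)(C)OC(=O)C=C[C@]4(C)[C@H]21)C3 | target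

Total step count: 22. Longest linear sequence: 21 steps (steps 1–6 and 8–22, from (+)-verbenone).

Steps most likely to fail

Step 3
- What may go wrong: the vinyl carbon may migrate instead of the α′-methylene, the diazo compound may add to the enone as a dipole, or a second homologation may occur.
- Fallback: a cyclopropane-fragmentation ring expansion (Saegusa type) that sets out from 3 and comes back at 5. LDA and TMSCl give the cross-conjugated silyl dienol ether F1. Et2Zn and CH2I2 cyclopropanate its electron-rich enol ether bond to the siloxycyclopropane F2. FeCl3 in DMF opens the shared bond to the β-chloro cycloheptenone F3. Bu3SnH with AIBN then removes the chlorine to give 5.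

Step 15
- What may go wrong: C9 may be protonated from the wrong face, or the lactone may be over-reduced.
- Fallback: intramolecular hydride delivery that sets out from 17 (before the amine is introduced) and comes back at 26.
  - Sc(OTf)3 in CH2Cl2 should trigger a 1,5-hydride shift from the dioxolane C17–H, held on the required face by the C18 chain, to C9. The enolate should then close on the dioxolanylium carbon (hydride-transfer cyclisation) to give the ketal ketone F4.
  - Lombardo methylenation gives the methylene ketal F5.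
  - LDA and Eschenmoser's salt give the Mannich base F6.
  - MeI then NaHCO3 gives the methylene lactone ketal F7.
  - Aqueous HCl frees the ketone F8, and DBU closes ring E by Michael addition to give 26.

Step 22
- What may go wrong: the ruthenium carbene may fail to engage the neopentyl vinyl group, acrylate dimerisation may compete, or the strain of the trans-fused bicycle may prevent closure.
- Fallback: an olefination ring closure that sets out from 27 and comes back at 29. Diethylphosphonoacetic acid with DCC and DMAP gives the phosphonoacetate F9. OsO4 (cat.), NaIO4 and 2,6-lutidine cleave the monosubstituted C10 vinyl group to the aldehyde F10. LiCl and DBU in MeCN (Masamune–Roush conditions) then close ring A by intramolecular Horner–Wadsworth–Emmons reaction to give 29.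

Further compounds
F1 | step 3 | cross-conjugated silyl dienol ether | CC1=CC(O[Si](C)(C)C)=CC[C@H]1C(C)(C)O[Si](C)(C)C(C)(C)C
F2 | step 3 | siloxycyclopropane | CC1=CC2(O[Si](C)(C)C)CC2C[C@H]1C(C)(C)O[Si](C)(C)C(C)(C)C
F3 | step 3 | β-chloro cycloheptenone | CC1=CC(=O)CC(Cl)C[C@H]1C(C)(C)O[Si](C)(C)C(C)(C)C
F4 | step 15 | ketal ketone (ring D closed) | O=C1[C@@H]2C3(OCCO3)C(C)C[C@]4(CC[C@@H](C(C)(C)O[Si](C)(C)C(C)(C)C)[C@](C)(C=C)[C@H]24)[C@@]15COC(=O)C5
F5 | step 15 | methylene ketal | C=C1[C@@H]2C3(OCCO3)C(C)C[C@]4(CC[C@@H](C(C)(C)O[Si](C)(C)C(C)(C)C)[C@](C)(C=C)[C@H]24)[C@@]15COC(=O)C5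
F6 | step 15 | Mannich base ketal | C=C1[C@@H]2C3(OCCO3)C(C)C[C@]4(CC[C@@H](C(C)(C)O[Si](C)(C)C(C)(C)C)[C@](C)(C=C)[C@H]24)[C@@]15COC(=O)C5CN(C)C
F7 | step 15 | methylene lactone ketal | C=C1[C@@H]2C3(OCCO3)C(C)C[C@]4(CC[C@@H](C(C)(C)O[Si](C)(C)C(C)(C)C)[C@](C)(C=C)[C@H]24)[C@@]15COC(=O)C5=C
F8 | step 15 | methylene lactone ketone | C=C1[C@@H]2C(=O)C(C)C[C@]4(CC[C@@H](C(C)(C)O[Si](C)(C)C(C)(C)C)[C@](C)(C=C)[C@H]24)[C@@]15COC(=O)C5=C
F9 | step 22 | phosphonoacetate | C=C1[C@@H]2C(=O)[C@]3(C)C[C@@H]4C(=O)OC[C@]14[C@@]1(CC[C@@H](C(C)(C)OC(=O)CP(=O)(OCC)OCC)[C@](C)(C=C)[C@H]21)C3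
F10 | step 22 | C10 aldehyde phosphonoacetate | C=C1[C@@H]2C(=O)[C@]3(C)C[C@@H]4C(=O)OC[C@]14[C@@]1(CC[C@@H](C(C)(C)OC(=O)CP(=O)(OCC)OCC)[C@](C)(C=O)[C@H]21)C3
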